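The earlier runs and the new flask come from a simulation from invented constants; noise was put on by code.

**The trap.** A flat curve tempted me to read an end of the chemistry into it, yet flatness says only that the rate is low, not why. The flask at 35 °C is the south-east run, and the east run is its hotter twin.

| flask | starting material | partner | second substrate | precatalyst | temperature | remark | time |
|---|---|---|---|---|---|---|---|
| south-east | 0.48 M | 1.44 M | 0.096 M | 16 mM | 35 °C | the very flask that is asked about, followed so far |  |
| east | 0.48 M | 1.44 M | 0.096 M | 16 mM | 41 °C | run made earlier |  |
| flask | 0.48 M | 1.44 M | 0.0960 M | 16 mM | 35 °C |  | 10 h |

- south-east (time / h: target / %): 0.833: 18.5; 2.50: 35.5; 5.00: 44.1; 8.00: 47.0; 10.0: 47.4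
- east (time / h: target / %): 0.833: 23.9; 2.50: 35.1; 5.00: 39.8; 8.00: 41.9; 10.0: 42.2

(each reading ± 1 percentage point)

- target that was removed still counts
- the earlier runs were read with a standard deviation of 1 percentage point
- additions bring no volume worth counting

- eta: at 10 h raise the temperature by 15 K, then wait 20 h
- delta: at 10 h add partner, 50.0% of the amount charged, then wait 20 h
- epsilon: at 10 h take out 90% of the target then present, then wait 20 h
- zeta: change nothing and wait 20 h more
- alpha: at 10 h add precatalyst, 100% of the amount charged, then wait 20 h

- target, in percent of the starting material first charged, at 10 h
- what to do for the largest gain in target; "none" if nothing gains more than 2 percentage points (eta / delta / epsilon / zeta / alpha / none)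
- target present, with what was taken out counted in, in percent of the starting material first charged, after epsilon
- target present, with what was taken out counted in, in percent of the starting material first charged, after alpha

**Fastest rung.** In the south-east run, the first reading gave a mean rate of 0.222 h⁻¹ in fractions of the charge. At that mean, the level of the last reading fills in 2.13 h. The east run began faster, at 0.287 h⁻¹, yet stood lower at 42.2%.

**Slowest rung.** From 5.00 h to 10.0 h, the south-east mean rate was 0.00660 h⁻¹, a fall by a factor of 33.6 as read. The reagents used for the target read at the end give a fall of 2.26 in a rate proportional to both, far less. A reverse step stayed possible, but I bet on the catalyst.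

**The budget.** I treated the fall of starting material as pseudo-first-order, with its rate constant scaled by the partner fraction and by catalyst exposure. My carried quantity is the catalyst budget: the logarithmic fall of starting material that one charge of precatalyst buys, per unit of mean partner fraction. With a mean partner fraction of 0.921, it came to 0.698. For a further equal charge, with the partner fraction held at what the last reading implies, I reckoned a gain of 23 percentage points, so 70.8% of target. Waiting 20 h at the late mean rate gives 13 points, which is less, and that rate was still falling as read. I chose the added precatalyst.

**The forecast.** It gave 47.5% now, alpha as best, 47.7% after epsilon and 69% after alpha, lower than my figure for alpha. Its ground was “I therefore take the catalyst to be essentially dead by 10 h”.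

**The result.** The flask gave 47.8%, with alpha best at a gain of 19 points. Epsilon gave 50.2% and alpha 66.3%.

    second substrate + partner + free catalyst → free catalyst + second product (k = 2.90 L² mol⁻² min⁻¹, Ea = 40.0 kJ mol⁻¹)
    starting material + partner + free catalyst → free catalyst + target (k = 1.70 L² mol⁻² min⁻¹, Ea = 37.0 kJ mol⁻¹)
    precatalyst → free catalyst (k = 0.0170 min⁻¹, Ea = 100 kJ mol⁻¹)
    2 free catalyst → spent catalyst (k = 22.0 L mol⁻¹ min⁻¹, Ea = 59.0 kJ mol⁻¹)
    starting material + partner → uncatalysed product (k = 2.50 × 10⁻⁴ L mol⁻¹ min⁻¹, Ea = 66.0 kJ mol⁻¹)
    (constants at 35 °C)

**The reason.** The plateau of this flask comes mainly from free catalyst pairing into spent catalyst: the run without that step reaches 98.0%, against 47.8%. At 10.0 h, 0.452% of the catalyst could still turn over. The flask also held uncatalysed product at that time, 9.84%, which my budget had not counted, so 42.3% of the starting material stood there. Put into the budget with 76.2% of the partner, that gives 17 points for alpha.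

**The neighbour.** The neighbour with 2.4 M of partner held the catalyst charge and the temperature, so I kept the budget, with the partner counted as a fraction of this flask's charge, and it gave 66.1% of target. The computed neighbour stands at 65.2%.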